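**Retrosynthetic overview**
1. The 19-O-dodecanoyl group goes on last. C11=C12 comes from a Wittig union of a C15 keto-phosphonium salt (β-ring, C7–C11, C19) with a C25 apo-aldehyde (C12–C7', ε-ring).
2. The C25 aldehyde comes from an ε-C15 phosphonium salt and the C10 trienedial. The ε-ring is not built: C6' is taken from (R)-α-ionone and C3' is set by allylic oxidation and CBS reduction.
3. The C15 keto-phosphonium salt comes from a Nozaki–Hiyama–Kishi C8–C9 coupling of the β-ring acetaldehyde with an (E)-2-iodobutene-1,4-diol unit (C19, C9–C11) made from but-2-yne-1,4-diol.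
4. The β-ring is the only ring formed (step 2): acetone (C4, C5, C18) and 3,3-dimethylpentanedial (C3, C2, C1, C6, C7) are joined by an aldol (C3–C4) and then an enolexo aldol condensation (C5=C6).
5. Enabling feature of the β-ring: O–C3 is β to C5, so C3(OH)–C4–C5 is an acetone aldol retron; C5=C6 becomes an aldol-condensation retron once exocyclic C7 is a formyl carbon; the C1 gem-dimethyl makes the C3–C2–C1–C6–C7 partner a symmetric dialdehyde with homotopic ends.

Key step: step 2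

Remarks: Carotenoid numbering is used for positions. It is assumed that (R)-α-ionone of high enantiomeric purity, (2E,4E,6E)-2,7-dimethylocta-2,4,6-trienedial and 3,3-dimethylpentane-1,5-diol are bought. The C8 carbinol of 17 is carried as an epimer mixture because step 12 removes that centre.

**Step 1**
Reactants: 1 3,3-dimethylpentane-1,5-diol
Product: 2 3,3-dimethylpentanedial
Conditions: (COCl)2, DMSO, CH2Cl2, −78 °C; Et3N, −78 °C → rt; used crude
Reagents that add atoms: none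
Why: In the Swern oxidation both hydroxyls are activated before base is added, so the dialdehyde should form without oxidation of an intermediate lactol to the lactone.

**Step 2**
Reactants: 2 3,3-dimethylpentanedial; 3 acetone
Product: 5 (4R)-4-hydroxy-2,6,6-trimethylcyclohex-1-ene-1-carbaldehyde, via hydroxy keto aldehyde 4 (not isolated)
Conditions: L-proline (30 mol %), acetone/CHCl3, rt; volatiles off at ≤25 °C; Bn2NH·CF3CO2H (30 mol %), toluene, 40 °C, same flask
Reagents that add atoms: none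
Why: Proposed new method: the L-proline enamine of acetone adds to the Re face of one of the two homotopic formyl groups of 2 through the carboxylic-acid-bridged chair transition state, which makes C3–C4 and fixes C3 as (S) in open-chain 4, that is (R) in the ring; 4 then rests mainly as its six-membered lactol, which keeps the second formyl group from a second acetone aldol. After acetone is stripped, the secondary ammonium salt turns the free formyl group of 4 into its enamine, whose carbon C6 attacks the methyl ketone C5, and E1cB loss of water through the iminium ion gives the tetrasubstituted C5=C6 enal 5. The closest known reactions are the proline-catalysed acetone aldol of α-unbranched aldehydes and the amine-salt cyclodehydration of keto aldehydes to cycloalkene-1-carbaldehydes; their merger on a 1,5-dialdehyde as a formal [4+2] annulation is the new element. The only ring closes in the 6-(enolexo)-exo-trig aldol mode, and the only new stereocentre, C3, is under catalyst control. The step needs mono-addition (lactol masking, and neopentyl-type α-carbons that also slow aldehyde self-aldol), closure through the aldehyde enamine and not the ketone (a secondary ammonium salt condenses far faster with a formyl group than with a methyl ketone), and survival of the C3 hydroxyl against vinylogous β-elimination (weakly acidic medium, 40 °C at most).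

**Step 3**
Reactants: 5 (4R)-4-hydroxy-2,6,6-trimethylcyclohex-1-ene-1-carbaldehyde
Product: 6 (4R)-4-[(tert-butyldimethylsilyl)oxy]-2,6,6-trimethylcyclohex-1-ene-1-carbaldehyde
Conditions: TBSCl, imidazole, DMF, 0 °C → rt
Reagents that add atoms: tert-butyldimethylsilyl chloride CC(C)(C)[Si](C)(C)Cl
Why: Standard silylation of a secondary alcohol under mild base should cap the hydroxyl that is otherwise prone to vinylogous dehydration.

**Step 4**
Reactants: 6 (4R)-4-[(tert-butyldimethylsilyl)oxy]-2,6,6-trimethylcyclohex-1-ene-1-carbaldehyde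
Product: 7 tert-butyl{[(1R)-4-ethenyl-3,5,5-trimethylcyclohex-3-en-1-yl]oxy}dimethylsilane
Conditions: Ph3PCH3Br, KOtBu, THF, 0 °C → rt
Reagents that add atoms: methyltriphenylphosphonium bromide C[P+](c1ccccc1)(c1ccccc1)c1ccccc1.[Br-]
Why: Wittig methylenation with the small unstabilised ylide should reach the hindered formyl group faster than it deprotonates the γ-position.

**Step 5**
Reactants: 7 tert-butyl{[(1R)-4-ethenyl-3,5,5-trimethylcyclohex-3-en-1-yl]oxy}dimethylsilane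
Product: 9 2-[(4R)-4-[(tert-butyldimethylsilyl)oxy]-2,6,6-trimethylcyclohex-1-en-1-yl]ethan-1-ol, via alkylborane 8 (not isolated)
Conditions: 9-BBN, THF, 0 °C → rt; then aq. NaOH, H2O2, 0 °C
Reagents that add atoms: hydrogen peroxide OO
Why: In the hydroboration–oxidation, 9-BBN should add only to the monosubstituted terminal alkene with boron on C8, leaving the tetrasubstituted ring alkene in place.

**Step 6**
Reactants: 9 2-[(4R)-4-[(tert-butyldimethylsilyl)oxy]-2,6,6-trimethylcyclohex-1-en-1-yl]ethan-1-ol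
Product: 10 2-[(4R)-4-[(tert-butyldimethylsilyl)oxy]-2,6,6-trimethylcyclohex-1-en-1-yl]acetaldehyde
Conditions: Dess–Martin periodinane, pyridine, CH2Cl2, 0 °C → rt; used at once
Reagents that add atoms: none
Why: Dess–Martin oxidation under buffered, non-basic conditions should give the β,γ-unsaturated aldehyde without moving C5=C6 into conjugation.

**Step 7**
Reactants: 11 but-2-yne-1,4-diol
Product: 12 (2E)-2-(tributylstannyl)but-2-ene-1,4-diol
Conditions: Bu3SnH, PdCl2(PPh3)2 (cat.), THF, 0 °C → rt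
Reagents that add atoms: tributyltin hydride CCCC[SnH](CCCC)CCCC
Why: Palladium-catalysed hydrostannation adds H and Sn syn across the symmetric alkyne, so one regio- and stereoisomer with the two hydroxymethyl groups cis should result.

**Step 8**
Reactants: 12 (2E)-2-(tributylstannyl)but-2-ene-1,4-diol
Product: 13 (2E)-4-[(tert-butyldimethylsilyl)oxy]-2-(tributylstannyl)but-2-en-1-ol
Conditions: TBSCl (1.0 equiv), imidazole, CH2Cl2, −20 °C
Reagents that add atoms: tert-butyldimethylsilyl chloride CC(C)(C)[Si](C)(C)Cl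
Why: Kinetic silylation should go to the hydroxymethyl group remote from the bulky Bu3Sn substituent (the future C11 oxygen).

**Step 9**
Reactants: 13 (2E)-4-[(tert-butyldimethylsilyl)oxy]-2-(tributylstannyl)but-2-en-1-ol
Product: 14 (2E)-1-[(tert-butyldiphenylsilyl)oxy]-4-[(tert-butyldimethylsilyl)oxy]-2-(tributylstannyl)but-2-ene
Conditions: TBDPSCl, imidazole, DMF, rt
Reagents that add atoms: tert-butyldiphenylsilyl chloride CC(C)(C)[Si](Cl)(c1ccccc1)c1ccccc1
Why: Silylation of the remaining hydroxyl (the future C19 oxygen) with the more acid-stable TBDPS group makes the two primary ethers distinguishable later.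

**Step 10**
Reactants: 14 (2E)-1-[(tert-butyldiphenylsilyl)oxy]-4-[(tert-butyldimethylsilyl)oxy]-2-(tributylstannyl)but-2-ene
Product: 15 (2E)-1-[(tert-butyldiphenylsilyl)oxy]-4-[(tert-butyldimethylsilyl)oxy]-2-iodobut-2-ene
Conditions: I2, CH2Cl2, 0 °C
Reagents that add atoms: iodine II
Why: Iododestannylation replaces tin by iodine with retention of the alkene geometry.

**Step 11**
Reactants: 10 2-[(4R)-4-[(tert-butyldimethylsilyl)oxy]-2,6,6-trimethylcyclohex-1-en-1-yl]acetaldehyde; 15 (2E)-1-[(tert-butyldiphenylsilyl)oxy]-4-[(tert-butyldimethylsilyl)oxy]-2-iodobut-2-ene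
Product: 17 (3E)-1-[(4R)-4-[(tert-butyldimethylsilyl)oxy]-2,6,6-trimethylcyclohex-1-en-1-yl]-5-[(tert-butyldimethylsilyl)oxy]-3-{[(tert-butyldiphenylsilyl)oxy]methyl}pent-3-en-2-ol (C2 epimers), via vinylchromium dichloride 16 (not isolated)
Conditions: CrCl2 (excess), NiCl2 (cat.), DMSO/THF, rt
Reagents that add atoms: none
Why: In the Nozaki–Hiyama–Kishi coupling, zerovalent nickel inserts into the C–I bond and transmetalation gives a non-basic vinyl species of trivalent chromium that adds 1,2 to the enolisable β,γ-unsaturated aldehyde with retention of alkene geometry; the C8 carbinol forms without control and is oxidised in step 12.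

**Step 12**
Reactants: 17 (3E)-1-[(4R)-4-[(tert-butyldimethylsilyl)oxy]-2,6,6-trimethylcyclohex-1-en-1-yl]-5-[(tert-butyldimethylsilyl)oxy]-3-{[(tert-butyldiphenylsilyl)oxy]methyl}pent-3-en-2-ol
Product: 18 (3E)-1-[(4R)-4-[(tert-butyldimethylsilyl)oxy]-2,6,6-trimethylcyclohex-1-en-1-yl]-5-[(tert-butyldimethylsilyl)oxy]-3-{[(tert-butyldiphenylsilyl)oxy]methyl}pent-3-en-2-one
Conditions: Dess–Martin periodinane, pyridine, CH2Cl2, 0 °C
Reagents that add atoms: none
Why: Dess–Martin oxidation of the allylic alcohol should give the C8 enone under non-basic conditions that leave C5=C6 β,γ to the new ketone.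

**Step 13**
Reactants: 18 (3E)-1-[(4R)-4-[(tert-butyldimethylsilyl)oxy]-2,6,6-trimethylcyclohex-1-en-1-yl]-5-[(tert-butyldimethylsilyl)oxy]-3-{[(tert-butyldiphenylsilyl)oxy]methyl}pent-3-en-2-one
Product: 19 (3E)-1-[(4R)-4-[(tert-butyldimethylsilyl)oxy]-2,6,6-trimethylcyclohex-1-en-1-yl]-3-{[(tert-butyldiphenylsilyl)oxy]methyl}-5-hydroxypent-3-en-2-one
Conditions: pyridinium p-toluenesulfonate (cat.), MeOH/CH2Cl2, 0 °C → rt
Reagents that add atoms: none
Why: Mild acid methanolysis should cleave the primary allylic TBS ether faster than the secondary ring TBS ether and the primary TBDPS ether.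

**Step 14**
Reactants: 19 (3E)-1-[(4R)-4-[(tert-butyldimethylsilyl)oxy]-2,6,6-trimethylcyclohex-1-en-1-yl]-3-{[(tert-butyldiphenylsilyl)oxy]methyl}-5-hydroxypent-3-en-2-one
Product: 21 [(2E)-5-[(4R)-4-[(tert-butyldimethylsilyl)oxy]-2,6,6-trimethylcyclohex-1-en-1-yl]-3-{[(tert-butyldiphenylsilyl)oxy]methyl}-4-oxopent-2-en-1-yl]triphenylphosphonium bromide, via allylic bromide 20 (not isolated)
Conditions: CBr4, PPh3, CH2Cl2, 0 °C; then PPh3, MeCN, rt
Reagents that add atoms: carbon tetrabromide BrC(Br)(Br)Br; triphenylphosphine c1ccc(cc1)P(c1ccccc1)c1ccccc1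
Why: Appel bromination of the primary allylic alcohol followed by SN2 alkylation of PPh3 by the reactive γ-bromo enone should give the salt under neutral conditions.

**Step 15**
Reactants: 22 (R)-α-ionone, (3E)-4-[(1R)-2,6,6-trimethylcyclohex-2-en-1-yl]but-3-en-2-one
Product: 23 ethyl (2E,4E)-3-methyl-5-[(1R)-2,6,6-trimethylcyclohex-2-en-1-yl]penta-2,4-dienoate
Conditions: (EtO)2P(O)CH2CO2Et, NaH, THF, 0 °C → rt; minor (2Z) isomer removed by chromatography
Reagents that add atoms: triethyl phosphonoacetate CCOC(=O)CP(=O)(OCC)OCC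
Why: Horner–Wadsworth–Emmons olefination of the methyl ketone should favour the (2E)-dienoate, and the weakly basic phosphonate anion should not epimerise C6'.

**Step 16**
Reactants: 23 ethyl (2E,4E)-3-methyl-5-[(1R)-2,6,6-trimethylcyclohex-2-en-1-yl]penta-2,4-dienoate
Product: 24 ethyl (2E,4E)-3-methyl-5-[(1R)-2,6,6-trimethyl-4-oxocyclohex-2-en-1-yl]penta-2,4-dienoate
Conditions: Rh2(cap)4 (dirhodium tetrakis(caprolactamate), cat.), t-BuOOH (aq.), K2CO3 (cat.), CH2Cl2, rt
Reagents that add atoms: tert-butyl hydroperoxide CC(C)(C)OO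
Why: Peroxyl-radical allylic oxidation should convert the ring methylene next to the trisubstituted alkene (C3') into the enone, while the tertiary C6'–H is shielded by the gem-dimethyl group and the side chain.

**Step 17**
Reactants: 24 ethyl (2E,4E)-3-methyl-5-[(1R)-2,6,6-trimethyl-4-oxocyclohex-2-en-1-yl]penta-2,4-dienoate
Product: 25 ethyl (2E,4E)-5-[(1R,4R)-4-hydroxy-2,6,6-trimethylcyclohex-2-en-1-yl]-3-methylpenta-2,4-dienoate
Conditions: (S)-2-methyl-CBS-oxazaborolidine (cat.), catecholborane, toluene, −78 °C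
Reagents that add atoms: none
Why: In the CBS reduction the alkenyl flank of the ring ketone should act as the large group, so the (S)-catalyst should deliver hydride to the face that gives the (3'R) carbinol trans to the side chain, and catecholborane should leave the dienoate untouched.

**Step 18**
Reactants: 25 ethyl (2E,4E)-5-[(1R,4R)-4-hydroxy-2,6,6-trimethylcyclohex-2-en-1-yl]-3-methylpenta-2,4-dienoate
Product: 26 ethyl (2E,4E)-5-[(1R,4R)-4-[(tert-butyldimethylsilyl)oxy]-2,6,6-trimethylcyclohex-2-en-1-yl]-3-methylpenta-2,4-dienoate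
Conditions: TBSCl, imidazole, DMF, rt
Reagents that add atoms: tert-butyldimethylsilyl chloride CC(C)(C)[Si](C)(C)Cl
Why: Standard silylation should protect the acid-labile allylic hydroxyl for the later steps.

**Step 19**
Reactants: 26 ethyl (2E,4E)-5-[(1R,4R)-4-[(tert-butyldimethylsilyl)oxy]-2,6,6-trimethylcyclohex-2-en-1-yl]-3-methylpenta-2,4-dienoate
Product: 27 (2E,4E)-5-[(1R,4R)-4-[(tert-butyldimethylsilyl)oxy]-2,6,6-trimethylcyclohex-2-en-1-yl]-3-methylpenta-2,4-dien-1-ol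
Conditions: i-Bu2AlH, CH2Cl2, −78 °C; aq. potassium sodium tartrate work-up
Reagents that add atoms: none
Why: i-Bu2AlH should reduce the conjugated ester 1,2 to the allylic alcohol without touching the diene.

**Step 20**
Reactants: 27 (2E,4E)-5-[(1R,4R)-4-[(tert-butyldimethylsilyl)oxy]-2,6,6-trimethylcyclohex-2-en-1-yl]-3-methylpenta-2,4-dien-1-ol
Product: 28 [(2E,4E)-5-[(1R,4R)-4-[(tert-butyldimethylsilyl)oxy]-2,6,6-trimethylcyclohex-2-en-1-yl]-3-methylpenta-2,4-dien-1-yl]triphenylphosphonium bromide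
Conditions: PPh3·HBr, CH2Cl2, 0 °C → rt
Reagents that add atoms: triphenylphosphine hydrobromide [Br-].c1ccc(cc1)[PH+](c1ccccc1)c1ccccc1
Why: Triphenylphosphine hydrobromide ionises the dienylic alcohol and PPh3 captures the delocalised cation at the primary terminus, while the aprotic medium should spare the silyl ether.

**Step 21**
Reactants: 28 [(2E,4E)-5-[(1R,4R)-4-[(tert-butyldimethylsilyl)oxy]-2,6,6-trimethylcyclohex-2-en-1-yl]-3-methylpenta-2,4-dien-1-yl]triphenylphosphonium bromide; 29 (2E,4E,6E)-2,7-dimethylocta-2,4,6-trienedial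
Product: 31 (2E,4E,6E,8E,10E,12E)-13-[(1R,4R)-4-[(tert-butyldimethylsilyl)oxy]-2,6,6-trimethylcyclohex-2-en-1-yl]-2,7,11-trimethyltrideca-2,4,6,8,10,12-hexaenal, via ylide 30 (not isolated)
Conditions: 29 (excess), 1,2-epoxybutane, EtOH, reflux, dark, argon
Reagents that add atoms: none
Why: In this Wittig reaction the excess of dialdehyde should hold the olefination at the mono stage, and the heating should equilibrate the new disubstituted double bond to E.

**Step 22**
Reactants: 21 [(2E)-5-[(4R)-4-[(tert-butyldimethylsilyl)oxy]-2,6,6-trimethylcyclohex-1-en-1-yl]-3-{[(tert-butyldiphenylsilyl)oxy]methyl}-4-oxopent-2-en-1-yl]triphenylphosphonium bromide; 31 (2E,4E,6E,8E,10E,12E)-13-[(1R,4R)-4-[(tert-butyldimethylsilyl)oxy]-2,6,6-trimethylcyclohex-2-en-1-yl]-2,7,11-trimethyltrideca-2,4,6,8,10,12-hexaenal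
Product: 33 (3R,3'R,6'R)-3,3'-bis[(tert-butyldimethylsilyl)oxy]-19-[(tert-butyldiphenylsilyl)oxy]-7,8-dihydro-β,ε-caroten-8-one, via ylide 32 (not isolated)
Conditions: 1,2-epoxybutane, EtOH/CH2Cl2, 60 °C, dark, argon
Reagents that add atoms: none
Why: The vinylogously ketone-stabilised ylide should olefinate the polyenal at C11 with E preference under base-free epoxide conditions that limit enolisation at C7, and the all-E isomer is the thermodynamically favoured one at C9 and C11 if equilibration occurs.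

**Step 23**
Reactants: 33 (3R,3'R,6'R)-3,3'-bis[(tert-butyldimethylsilyl)oxy]-19-[(tert-butyldiphenylsilyl)oxy]-7,8-dihydro-β,ε-caroten-8-one
Product: 34 siphonaxanthin, (3R,3'R,6'R)-3,3',19-trihydroxy-7,8-dihydro-β,ε-caroten-8-one
Conditions: Bu4NF, AcOH, THF, 0 °C → rt, dark
Reagents that add atoms: none
Why: Fluoride cleaves all three silyl ethers, and the acetic acid buffer should keep the β,γ-unsaturated ketone from enolising.

**Step 24**
Reactants: 34 siphonaxanthin
Product: 35 siphonaxanthin 19-dodecanoate (target, CNP0415583.1)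
Conditions: dodecanoyl chloride (1.05 equiv), 2,4,6-collidine, CH2Cl2, −40 °C, dark
Reagents that add atoms: dodecanoyl chloride CCCCCCCCCCCC(=O)Cl
Why: At low temperature with a hindered, non-nucleophilic base the primary allylic C19 hydroxyl should be acylated much faster than the two secondary ring hydroxyls.

**Compound list**
1 | 3,3-dimethylpentane-1,5-diol | OCCC(C)(C)CCO | starting material
2 | 3,3-dimethylpentanedial | O=CCC(C)(C)CC=O | intermediate
3 | acetone | CC(C)=O | starting material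
4 | (5S)-5-hydroxy-3,3-dimethyl-7-oxooctanal (in equilibrium with its lactol) | CC(=O)C[C@@H](O)CC(C)(C)CC=O | intermediate
5 | (4R)-4-hydroxy-2,6,6-trimethylcyclohex-1-ene-1-carbaldehyde | O=CC1=C(C)C[C@@H](O)CC1(C)C | intermediate
6 | (4R)-4-[(tert-butyldimethylsilyl)oxy]-2,6,6-trimethylcyclohex-1-ene-1-carbaldehyde | O=CC1=C(C)C[C@@H](O[Si](C)(C)C(C)(C)C)CC1(C)C | intermediate
7 | tert-butyl{[(1R)-4-ethenyl-3,5,5-trimethylcyclohex-3-en-1-yl]oxy}dimethylsilane | C=CC1=C(C)C[C@@H](O[Si](C)(C)C(C)(C)C)CC1(C)C | intermediate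
8 | 9-{2-[(4R)-4-[(tert-butyldimethylsilyl)oxy]-2,6,6-trimethylcyclohex-1-en-1-yl]ethyl}-9-borabicyclo[3.3.1]nonane | C1CCC2CCCC1B2CCC1=C(C)C[C@@H](O[Si](C)(C)C(C)(C)C)CC1(C)C | intermediate
9 | 2-[(4R)-4-[(tert-butyldimethylsilyl)oxy]-2,6,6-trimethylcyclohex-1-en-1-yl]ethan-1-ol | OCCC1=C(C)C[C@@H](O[Si](C)(C)C(C)(C)C)CC1(C)C | intermediate
10 | 2-[(4R)-4-[(tert-butyldimethylsilyl)oxy]-2,6,6-trimethylcyclohex-1-en-1-yl]acetaldehyde | O=CCC1=C(C)C[C@@H](O[Si](C)(C)C(C)(C)C)CC1(C)C | intermediate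
11 | but-2-yne-1,4-diol | OCC#CCO | starting material
12 | (2E)-2-(tributylstannyl)but-2-ene-1,4-diol | OC/C(=C\CO)[Sn](CCCC)(CCCC)CCCC | intermediate
13 | (2E)-4-[(tert-butyldimethylsilyl)oxy]-2-(tributylstannyl)but-2-en-1-ol | OC/C(=C\CO[Si](C)(C)C(C)(C)C)[Sn](CCCC)(CCCC)CCCC | intermediate
14 | (2E)-1-[(tert-butyldiphenylsilyl)oxy]-4-[(tert-butyldimethylsilyl)oxy]-2-(tributylstannyl)but-2-ene | CC(C)(C)[Si](c1ccccc1)(c1ccccc1)OC/C(=C\CO[Si](C)(C)C(C)(C)C)[Sn](CCCC)(CCCC)CCCC | intermediate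
15 | (2E)-1-[(tert-butyldiphenylsilyl)oxy]-4-[(tert-butyldimethylsilyl)oxy]-2-iodobut-2-ene | CC(C)(C)[Si](c1ccccc1)(c1ccccc1)OC/C(I)=C\CO[Si](C)(C)C(C)(C)C | intermediate
16 | vinylchromium dichloride from 15 | CC(C)(C)[Si](c1ccccc1)(c1ccccc1)OC/C([Cr](Cl)Cl)=C\CO[Si](C)(C)C(C)(C)C | intermediate
17 | (3E)-1-[(4R)-4-[(tert-butyldimethylsilyl)oxy]-2,6,6-trimethylcyclohex-1-en-1-yl]-5-[(tert-butyldimethylsilyl)oxy]-3-{[(tert-butyldiphenylsilyl)oxy]methyl}pent-3-en-2-ol (C2 epimers) | CC(C)(C)[Si](C)(C)OC/C=C(\CO[Si](c1ccccc1)(c1ccccc1)C(C)(C)C)C(O)CC1=C(C)C[C@@H](O[Si](C)(C)C(C)(C)C)CC1(C)C | intermediate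
18 | (3E)-1-[(4R)-4-[(tert-butyldimethylsilyl)oxy]-2,6,6-trimethylcyclohex-1-en-1-yl]-5-[(tert-butyldimethylsilyl)oxy]-3-{[(tert-butyldiphenylsilyl)oxy]methyl}pent-3-en-2-one | CC(C)(C)[Si](C)(C)OC/C=C(\CO[Si](c1ccccc1)(c1ccccc1)C(C)(C)C)C(=O)CC1=C(C)C[C@@H](O[Si](C)(C)C(C)(C)C)CC1(C)C | intermediate
19 | (3E)-1-[(4R)-4-[(tert-butyldimethylsilyl)oxy]-2,6,6-trimethylcyclohex-1-en-1-yl]-3-{[(tert-butyldiphenylsilyl)oxy]methyl}-5-hydroxypent-3-en-2-one | OC/C=C(\CO[Si](c1ccccc1)(c1ccccc1)C(C)(C)C)C(=O)CC1=C(C)C[C@@H](O[Si](C)(C)C(C)(C)C)CC1(C)C | intermediate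
20 | (3E)-5-bromo-1-[(4R)-4-[(tert-butyldimethylsilyl)oxy]-2,6,6-trimethylcyclohex-1-en-1-yl]-3-{[(tert-butyldiphenylsilyl)oxy]methyl}pent-3-en-2-one | BrC/C=C(\CO[Si](c1ccccc1)(c1ccccc1)C(C)(C)C)C(=O)CC1=C(C)C[C@@H](O[Si](C)(C)C(C)(C)C)CC1(C)C | intermediate
21 | [(2E)-5-[(4R)-4-[(tert-butyldimethylsilyl)oxy]-2,6,6-trimethylcyclohex-1-en-1-yl]-3-{[(tert-butyldiphenylsilyl)oxy]methyl}-4-oxopent-2-en-1-yl]triphenylphosphonium bromide | [Br-].c1ccc(cc1)[P+](c1ccccc1)(c1ccccc1)C/C=C(\CO[Si](c1ccccc1)(c1ccccc1)C(C)(C)C)C(=O)CC1=C(C)C[C@@H](O[Si](C)(C)C(C)(C)C)CC1(C)C | intermediate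
22 | (R)-α-ionone, (3E)-4-[(1R)-2,6,6-trimethylcyclohex-2-en-1-yl]but-3-en-2-one | CC(=O)/C=C/[C@H]1C(C)=CCCC1(C)C | starting material
23 | ethyl (2E,4E)-3-methyl-5-[(1R)-2,6,6-trimethylcyclohex-2-en-1-yl]penta-2,4-dienoate | CCOC(=O)/C=C(C)/C=C/[C@H]1C(C)=CCCC1(C)C | intermediate
24 | ethyl (2E,4E)-3-methyl-5-[(1R)-2,6,6-trimethyl-4-oxocyclohex-2-en-1-yl]penta-2,4-dienoate | CCOC(=O)/C=C(C)/C=C/[C@H]1C(C)=CC(=O)CC1(C)C | intermediate
25 | ethyl (2E,4E)-5-[(1R,4R)-4-hydroxy-2,6,6-trimethylcyclohex-2-en-1-yl]-3-methylpenta-2,4-dienoate | CCOC(=O)/C=C(C)/C=C/[C@H]1C(C)=C[C@H](O)CC1(C)C | intermediate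
26 | ethyl (2E,4E)-5-[(1R,4R)-4-[(tert-butyldimethylsilyl)oxy]-2,6,6-trimethylcyclohex-2-en-1-yl]-3-methylpenta-2,4-dienoate | CCOC(=O)/C=C(C)/C=C/[C@H]1C(C)=C[C@H](O[Si](C)(C)C(C)(C)C)CC1(C)C | intermediate
27 | (2E,4E)-5-[(1R,4R)-4-[(tert-butyldimethylsilyl)oxy]-2,6,6-trimethylcyclohex-2-en-1-yl]-3-methylpenta-2,4-dien-1-ol | OC/C=C(C)/C=C/[C@H]1C(C)=C[C@H](O[Si](C)(C)C(C)(C)C)CC1(C)C | intermediate
28 | [(2E,4E)-5-[(1R,4R)-4-[(tert-butyldimethylsilyl)oxy]-2,6,6-trimethylcyclohex-2-en-1-yl]-3-methylpenta-2,4-dien-1-yl]triphenylphosphonium bromide | [Br-].c1ccc(cc1)[P+](c1ccccc1)(c1ccccc1)C/C=C(C)/C=C/[C@H]1C(C)=C[C@H](O[Si](C)(C)C(C)(C)C)CC1(C)C | intermediate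
29 | (2E,4E,6E)-2,7-dimethylocta-2,4,6-trienedial | O=C/C(C)=C/C=C/C=C(C)/C=O | starting material
30 | ylide of 28 | c1ccc(cc1)P(c1ccccc1)(c1ccccc1)=C/C=C(C)/C=C/[C@H]1C(C)=C[C@H](O[Si](C)(C)C(C)(C)C)CC1(C)C | intermediate
31 | (2E,4E,6E,8E,10E,12E)-13-[(1R,4R)-4-[(tert-butyldimethylsilyl)oxy]-2,6,6-trimethylcyclohex-2-en-1-yl]-2,7,11-trimethyltrideca-2,4,6,8,10,12-hexaenal | O=C/C(C)=C/C=C/C=C(C)/C=C/C=C(C)/C=C/[C@H]1C(C)=C[C@H](O[Si](C)(C)C(C)(C)C)CC1(C)C | intermediate
32 | ylide of 21 | c1ccc(cc1)P(c1ccccc1)(c1ccccc1)=C/C=C(\CO[Si](c1ccccc1)(c1ccccc1)C(C)(C)C)C(=O)CC1=C(C)C[C@@H](O[Si](C)(C)C(C)(C)C)CC1(C)C | intermediate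
33 | (3R,3'R,6'R)-3,3'-bis[(tert-butyldimethylsilyl)oxy]-19-[(tert-butyldiphenylsilyl)oxy]-7,8-dihydro-β,ε-caroten-8-one | CC(C)(C)[Si](c1ccccc1)(c1ccccc1)OC\C(=C/C=C/C(C)=C/C=C/C=C(C)/C=C/C=C(C)/C=C/[C@H]1C(C)=C[C@H](O[Si](C)(C)C(C)(C)C)CC1(C)C)C(=O)CC1=C(C)C[C@@H](O[Si](C)(C)C(C)(C)C)CC1(C)C | intermediate
34 | siphonaxanthin, (3R,3'R,6'R)-3,3',19-trihydroxy-7,8-dihydro-β,ε-caroten-8-one | OC\C(=C/C=C/C(C)=C/C=C/C=C(C)/C=C/C=C(C)/C=C/[C@H]1C(C)=C[C@H](O)CC1(C)C)C(=O)CC1=C(C)C[C@@H](O)CC1(C)C | intermediate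
35 | siphonaxanthin 19-dodecanoate (CNP0415583.1) | CCCCCCCCCCCC(=O)OC\C(=C/C=C/C(C)=C/C=C/C=C(C)/C=C/C=C(C)/C=C/[C@H]1C(C)=C[C@H](O)CC1(C)C)C(=O)CC1=C(C)C[C@@H](O)CC1(C)C | target

**Step count and risks**
Total steps: 24. Longest linear sequence: 13 steps (steps 1–6, 11–14, 22–24).

Steps most likely to fail:

1. Step 2 (proposed new method). Acetone may add to both formyl groups before ring closure, the C3 hydroxyl may be lost by vinylogous β-elimination during the amine-salt stage, and facial selectivity on a β-quaternary aldehyde may be low. The fallback uses known reactions only, sets out from 1 and comes back at 6. Diol 1 is mono-alkylated (NaH, 4-methoxybenzyl chloride, DMF) to 5-[(4-methoxybenzyl)oxy]-3,3-dimethylpentan-1-ol F1, and Swern oxidation gives 5-[(4-methoxybenzyl)oxy]-3,3-dimethylpentanal F2. The L-proline acetone aldol, now on a mono-aldehyde, gives (4S)-4-hydroxy-8-[(4-methoxybenzyl)oxy]-6,6-dimethyloctan-2-one F3, which is silylated (TBSOTf, 2,6-lutidine) to (4S)-4-[(tert-butyldimethylsilyl)oxy]-8-[(4-methoxybenzyl)oxy]-6,6-dimethyloctan-2-one F4. DDQ in buffered wet CH2Cl2 frees (4S)-4-[(tert-butyldimethylsilyl)oxy]-8-hydroxy-6,6-dimethyloctan-2-one F5, Dess–Martin oxidation gives (5S)-5-[(tert-butyldimethylsilyl)oxy]-3,3-dimethyl-7-oxooctanal F6, and Bn2NH·CF3CO2H in toluene closes F6 by the enolexo aldol condensation to 6.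

2. Step 22. The ylide is also a dienolate, so the C9=C10 geometry may scramble; enolisation at C7 may move C5=C6 into conjugation; and the stabilised ylide may olefinate the polyenal sluggishly. The fallback reverses the polarity of the union, sets out from 19 and 31 and comes back at 33. MnO2 oxidises 19 to (2E)-5-[(4R)-4-[(tert-butyldimethylsilyl)oxy]-2,6,6-trimethylcyclohex-1-en-1-yl]-3-{[(tert-butyldiphenylsilyl)oxy]methyl}-4-oxopent-2-enal F7. NaBH4 reduces 31 to (2E,4E,6E,8E,10E,12E)-13-[(1R,4R)-4-[(tert-butyldimethylsilyl)oxy]-2,6,6-trimethylcyclohex-2-en-1-yl]-2,7,11-trimethyltrideca-2,4,6,8,10,12-hexaen-1-ol F8, and PPh3·HBr converts it into the corresponding C25 triphenylphosphonium bromide F9. The ylide of F9 (NaN(SiMe3)2, THF, −78 °C) is combined with F7 at low temperature, where the formyl group should react before the ketone, to give 33.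

3. Step 17. Reagent control may be mismatched with the existing C6' centre, so hydride delivery may favour the 3',6'-cis carbinol. The fallback goes through inversion, sets out from 24 and comes back at 25. Luche reduction (NaBH4, CeCl3·7H2O, MeOH) gives the carbinol mixture, from which ethyl (2E,4E)-5-[(1R,4S)-4-hydroxy-2,6,6-trimethylcyclohex-2-en-1-yl]-3-methylpenta-2,4-dienoate F10 is separated. Mitsunobu reaction (4-nitrobenzoic acid, PPh3, diisopropyl azodicarboxylate) inverts C3' to ethyl (2E,4E)-3-methyl-5-[(1R,4R)-2,6,6-trimethyl-4-[(4-nitrobenzoyl)oxy]cyclohex-2-en-1-yl]penta-2,4-dienoate F11, and ethanolysis (K2CO3, EtOH) gives 25.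

**Further compounds**
F1 | step 2 | 5-[(4-methoxybenzyl)oxy]-3,3-dimethylpentan-1-ol | COc1ccc(COCCC(C)(C)CCO)cc1
F2 | step 2 | 5-[(4-methoxybenzyl)oxy]-3,3-dimethylpentanal | COc1ccc(COCCC(C)(C)CC=O)cc1
F3 | step 2 | (4S)-4-hydroxy-8-[(4-methoxybenzyl)oxy]-6,6-dimethyloctan-2-one | CC(=O)C[C@@H](O)CC(C)(C)CCOCc1ccc(OC)cc1
F4 | step 2 | (4S)-4-[(tert-butyldimethylsilyl)oxy]-8-[(4-methoxybenzyl)oxy]-6,6-dimethyloctan-2-one | CC(=O)C[C@@H](O[Si](C)(C)C(C)(C)C)CC(C)(C)CCOCc1ccc(OC)cc1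
F5 | step 2 | (4S)-4-[(tert-butyldimethylsilyl)oxy]-8-hydroxy-6,6-dimethyloctan-2-one | CC(=O)C[C@@H](O[Si](C)(C)C(C)(C)C)CC(C)(C)CCO
F6 | step 2 | (5S)-5-[(tert-butyldimethylsilyl)oxy]-3,3-dimethyl-7-oxooctanal | CC(=O)C[C@@H](O[Si](C)(C)C(C)(C)C)CC(C)(C)CC=O
F7 | step 22 | (2E)-5-[(4R)-4-[(tert-butyldimethylsilyl)oxy]-2,6,6-trimethylcyclohex-1-en-1-yl]-3-{[(tert-butyldiphenylsilyl)oxy]methyl}-4-oxopent-2-enal | O=C/C=C(\CO[Si](c1ccccc1)(c1ccccc1)C(C)(C)C)C(=O)CC1=C(C)C[C@@H](O[Si](C)(C)C(C)(C)C)CC1(C)C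
F8 | step 22 | (2E,4E,6E,8E,10E,12E)-13-[(1R,4R)-4-[(tert-butyldimethylsilyl)oxy]-2,6,6-trimethylcyclohex-2-en-1-yl]-2,7,11-trimethyltrideca-2,4,6,8,10,12-hexaen-1-ol | OC/C(C)=C/C=C/C=C(C)/C=C/C=C(C)/C=C/[C@H]1C(C)=C[C@H](O[Si](C)(C)C(C)(C)C)CC1(C)C
F9 | step 22 | [(2E,4E,6E,8E,10E,12E)-13-[(1R,4R)-4-[(tert-butyldimethylsilyl)oxy]-2,6,6-trimethylcyclohex-2-en-1-yl]-2,7,11-trimethyltrideca-2,4,6,8,10,12-hexaen-1-yl]triphenylphosphonium bromide | [Br-].c1ccc(cc1)[P+](c1ccccc1)(c1ccccc1)C/C(C)=C/C=C/C=C(C)/C=C/C=C(C)/C=C/[C@H]1C(C)=C[C@H](O[Si](C)(C)C(C)(C)C)CC1(C)C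
F10 | step 17 | ethyl (2E,4E)-5-[(1R,4S)-4-hydroxy-2,6,6-trimethylcyclohex-2-en-1-yl]-3-methylpenta-2,4-dienoate | CCOC(=O)/C=C(C)/C=C/[C@H]1C(C)=C[C@@H](O)CC1(C)C
F11 | step 17 | ethyl (2E,4E)-3-methyl-5-[(1R,4R)-2,6,6-trimethyl-4-[(4-nitrobenzoyl)oxy]cyclohex-2-en-1-yl]penta-2,4-dienoate | CCOC(=O)/C=C(C)/C=C/[C@H]1C(C)=C[C@H](OC(=O)c2ccc(cc2)[N+](=O)[O-])CC1(C)C
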